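**Retrosynthetic overview**

1. The target is read as (5S,6S,7S,10S)-6β,7α-diacetoxylabda-8,13E-dien-15-ol (labdane numbering; ring A = C1–C5/C10, ring B = C5–C10). The 6β,7α-diol comes from a C6 ketone (α-face hydroxylation of its dienolate at C7, then α-face hydride at C6), and C9–C11 from a B-alkyl Suzuki coupling of a C9 enol triflate.
2. Ring A is disconnected by a one-flask Michael addition/intramolecular Wittig [4+2] annulation of a ring B keto aldehyde with vinyltriphenylphosphonium bromide (the C1–C2 unit). It forms C1–C10 and C2=C3 (hydrogenated later) and the quaternary C10.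
3. Enabling feature: in the ring B precursor, C10–H is the only enolisable position of the C9 ketone (C8 is an sp2 carbon of the C7=C8–C9=O enone, C6 is a dimethyl ketal). The C3 aldehyde sits on the C4 gem-dimethyl carbon, so it cannot enolise and lies 1,4 to C10 (C10–C5–C4–C3).
4. Ring B, with all six carbons, both methyl groups and the C6/C9 oxygens, comes from 4,4-dimethoxy-2,6-dimethylcyclohexa-2,5-dienone. It is desymmetrised by a catalytic asymmetric Mukaiyama–Michael addition that forms C4–C5 and sets C5.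
5. Ring order: ring B (from an arene) first, ring A second, side chain last.

Key step: step 4

Remark: the oxazaborolidinium catalyst of step 2 is defined as the enantiomer that gives (R)-4; the sense of induction is to be established in a test run.

**Route**

Step 1
Reactants: 1 4-methoxy-2,6-dimethylphenol
Product: 2 4,4-dimethoxy-2,6-dimethylcyclohexa-2,5-dien-1-one
Conditions: PhI(OAc)2, MeOH, 0 °C
Reagents that add atoms: methanol, CO
Why: oxidative dearomatisation of a p-methoxyphenol with PhI(OAc)2 in methanol is the standard entry to p-quinone monoketals, and no stereocenter is formed.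

Step 2
Reactants: 2 4,4-dimethoxy-2,6-dimethylcyclohexa-2,5-dien-1-one; 3 1-methoxy-2-methyl-1-(trimethylsilyloxy)prop-1-ene
Product: 4 methyl 2-[(1R)-6,6-dimethoxy-2,4-dimethyl-3-(trimethylsilyloxy)cyclohexa-2,4-dien-1-yl]-2-methylpropanoate
Conditions: 3,3-diphenyl-1-(o-tolyl)tetrahydro-1H,3H-pyrrolo[1,2-c][1,3,2]oxazaborole (20 mol%, enantiomer chosen for (R)-4), Tf2NH (20 mol%), Ph3P=O (25 mol%), toluene, −40 → −20 °C; product used without chromatography
Reagents that add atoms: none
Why: a chiral oxazaborolidinium-catalysed Mukaiyama–Michael addition of an isobutyrate silyl ketene acetal to a cyclic enone should form C4–C5, with the catalyst-bound carbonyl differentiating the two enantiotopic faces of an enone β-carbon to set C5 (R), the flanking methyl groups suppressing 1,2-addition, and silyl transfer leaving the C9 ketone masked as its dienol ether.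

Step 3
Reactants: 4 methyl 2-[(1R)-6,6-dimethoxy-2,4-dimethyl-3-(trimethylsilyloxy)cyclohexa-2,4-dien-1-yl]-2-methylpropanoate
Product: 6 2-[(1R)-6,6-dimethoxy-2,4-dimethyl-3-oxocyclohex-4-en-1-yl]-2-methylpropanal (C2 epimers), via silyl dienol ether aldehyde 5 (not isolated)
Conditions: i-Bu2AlH (1.2 equiv), CH2Cl2, −78 °C; aqueous potassium sodium tartrate; then K2CO3 (0.1 equiv), MeOH, 0 °C
Reagents that add atoms: none
Why: half-reduction of an α-quaternary methyl ester by i-Bu2AlH should stop at the aldehyde through a stable tetrahedral aluminate while the ketone stays masked, and base-catalysed methanolysis of the Si–O bond then frees the ketone without acid, so the ketal and C5 are untouched and the new C10–H center is inconsequential.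

Step 4
Reactants: 6 2-[(1R)-6,6-dimethoxy-2,4-dimethyl-3-oxocyclohex-4-en-1-yl]-2-methylpropanal; 7 vinyltriphenylphosphonium bromide
Product: 10 (4aS,8aS)-4,4-dimethoxy-2,5,5,8a-tetramethyl-4a,5,8,8a-tetrahydronaphthalen-1(4H)-one, via sodium enolate 8 (not isolated), via phosphonium ylide 9 (not isolated)
Conditions: NaH (1.1 equiv), THF–DMF (4:1), 0 °C; then 7 (1.05 equiv) in portions, 0 → 23 °C
Reagents that add atoms: none
Why: Deprotonation can occur only at C10–H, giving the cross-conjugated sodium enolate, whose carbon terminus adds in Michael fashion to the vinylphosphonium salt (C1–C10) and so generates a non-stabilised ylide at C2 that closes onto the C3 aldehyde by intramolecular Wittig olefination (C2=C3) with loss of Ph3P=O. The closest known reaction type is the tandem Michael addition/intramolecular Wittig annulation of carbanions bearing a pendant carbonyl group with vinylphosphonium salts. Ring A is closed in the olefination event as a six-membered ring through a bicyclic oxaphosphetane, which can deliver only the endocyclic cis alkene. The one new stereocenter, quaternary C10, is controlled by the adjacent C5 center: the bulky C(CH3)2CHO group should sit pseudoaxial on the enolate to avoid allylic strain with the C10 methyl, so the electrophile enters anti to it, placing C1 trans to C4 and giving the trans ring fusion on closure. The step needs C- over O-alkylation (O-adducts should revert by β-elimination from their ylides while C-adducts are drained irreversibly by the Wittig closure) and ring closure over a second Michael addition of the ylide (secured by the proximity and reactivity of the aldehyde and by portionwise addition of one equivalent of the salt).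

Step 5
Reactants: 10 (4aS,8aS)-4,4-dimethoxy-2,5,5,8a-tetramethyl-4a,5,8,8a-tetrahydronaphthalen-1(4H)-one
Product: 11 (4aS,8aS)-4,4-dimethoxy-2,5,5,8a-tetramethyl-3,4,4a,5,6,7,8,8a-octahydronaphthalen-1(2H)-one (C2 epimers)
Conditions: H2 (1 atm), Pd/C, EtOAc, trace K2CO3, 23 °C
Reagents that add atoms: none
Why: catalytic hydrogenation should saturate both the cis-disubstituted C2=C3 alkene and the C7=C8 enone double bond while ketone and ketal are inert, and the new C8 center is erased in step 6.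

Step 6
Reactants: 11 (4aS,8aS)-4,4-dimethoxy-2,5,5,8a-tetramethyl-3,4,4a,5,6,7,8,8a-octahydronaphthalen-1(2H)-one
Product: 13 (4aS,8aS)-4,4-dimethoxy-2,5,5,8a-tetramethyl-3,4,4a,5,6,7,8,8a-octahydronaphthalen-1-yl trifluoromethanesulfonate, via potassium enolate 12 (not isolated)
Conditions: KN(SiMe3)2, THF, −78 → 0 °C; PhNTf2, 0 → 23 °C
Reagents that add atoms: N-phenylbis(trifluoromethanesulfonimide), O=S(=O)(N(c1ccccc1)S(=O)(=O)C(F)(F)F)C(F)(F)F
Why: the C9 ketone can enolise only toward C8 because C10 is quaternary, so enolate O-sulfonylation should give the tetrasubstituted C8=C9 enol triflate regiospecifically.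

Step 7
Reactants: 14 (2E)-3-methylpent-2-en-4-yn-1-ol
Product: 15 tert-butyl(dimethyl){[(2E)-3-methylpent-2-en-4-yn-1-yl]oxy}silane
Conditions: TBSCl, imidazole, DMF, 23 °C
Reagents that add atoms: tert-butyldimethylsilyl chloride, CC(C)(C)[Si](C)(C)Cl
Why: silylation of a primary allylic alcohol is routine and gives a protecting group that survives every later basic, reductive and mildly acidic step.

Step 8
Reactants: 15 tert-butyl(dimethyl){[(2E)-3-methylpent-2-en-4-yn-1-yl]oxy}silane
Product: 16 tert-butyl(dimethyl){[(2E)-3-methylpenta-2,4-dien-1-yl]oxy}silane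
Conditions: H2 (1 atm), Pd/CaCO3 poisoned with Pb(OAc)2 (Lindlar catalyst), quinoline, hexane, 23 °C, stopped after one equivalent of H2
Reagents that add atoms: none
Why: Lindlar semihydrogenation of the terminal alkyne of a conjugated enyne should stop at the diene and leave the E trisubstituted alkene untouched.

Step 9
Reactants: 13 (4aS,8aS)-4,4-dimethoxy-2,5,5,8a-tetramethyl-3,4,4a,5,6,7,8,8a-octahydronaphthalen-1-yl trifluoromethanesulfonate; 16 tert-butyl(dimethyl){[(2E)-3-methylpenta-2,4-dien-1-yl]oxy}silane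
Product: 18 tert-butyl({(2E)-5-[(4aS,8aS)-4,4-dimethoxy-2,5,5,8a-tetramethyl-3,4,4a,5,6,7,8,8a-octahydronaphthalen-1-yl]-3-methylpent-2-en-1-yl}oxy)dimethylsilane, via alkylborane 17 (not isolated)
Conditions: 16, 9-BBN-H dimer, THF, 0 → 23 °C; then 13, Pd(dppf)Cl2 (10 mol%), AsPh3, aqueous Cs2CO3, DMF, 60 °C
Reagents that add atoms: none
Why: 9-BBN should add anti-Markovnikov and chemoselectively to the monosubstituted terminal double bond of the diene, and the primary alkylborane then undergoes B-alkyl Suzuki–Miyaura coupling with the enol triflate to form C9–C11 with the tetrasubstituted C8=C9 alkene fixed in place; no stereocenter is formed.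

Step 10
Reactants: 18 tert-butyl({(2E)-5-[(4aS,8aS)-4,4-dimethoxy-2,5,5,8a-tetramethyl-3,4,4a,5,6,7,8,8a-octahydronaphthalen-1-yl]-3-methylpent-2-en-1-yl}oxy)dimethylsilane
Product: 19 (4aS,8aS)-4-[(3E)-5-{[tert-butyl(dimethyl)silyl]oxy}-3-methylpent-3-en-1-yl]-3,4a,8,8-tetramethyl-4a,5,6,7,8,8a-hexahydronaphthalen-1(2H)-one
Conditions: PPTS (10 mol%), acetone–H2O (20:1), 23 °C
Reagents that add atoms: water, O
Why: mild acid-catalysed hydrolysis of the dimethyl ketal should unveil the C6 ketone without cleaving the primary silyl ether, the trans ring fusion at C5 is the thermodynamic one, and any drift of the C8=C9 bond into conjugation is harmless because both enones give the same dienolate in step 11.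

Step 11
Reactants: 19 (4aS,8aS)-4-[(3E)-5-{[tert-butyl(dimethyl)silyl]oxy}-3-methylpent-3-en-1-yl]-3,4a,8,8-tetramethyl-4a,5,6,7,8,8a-hexahydronaphthalen-1(2H)-one
Product: 21 (2S,4aS,8aS)-4-[(3E)-5-{[tert-butyl(dimethyl)silyl]oxy}-3-methylpent-3-en-1-yl]-2-hydroxy-3,4a,8,8-tetramethyl-4a,5,6,7,8,8a-hexahydronaphthalen-1(2H)-one, via potassium dienolate 20 (not isolated)
Conditions: KN(SiMe3)2 (1.1 equiv), THF, −78 °C; 2-(phenylsulfonyl)-3-phenyloxaziridine, −78 °C; AcOH quench at −78 °C
Reagents that add atoms: 2-(phenylsulfonyl)-3-phenyloxaziridine, O=S(=O)(c1ccccc1)N1OC1c1ccccc1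
Why: deprotonation at the doubly activated C7 (α to C6=O and allylic) gives the extended dienolate, which in an enolate hydroxylation should react with the N-sulfonyloxaziridine at its α-carbon from the α face, because the axial C10 methyl and the 4β methyl shield the β face, giving the 7α-alcohol; the cold acidic quench prevents α-ketol isomerisation.

Step 12
Reactants: 21 (2S,4aS,8aS)-4-[(3E)-5-{[tert-butyl(dimethyl)silyl]oxy}-3-methylpent-3-en-1-yl]-2-hydroxy-3,4a,8,8-tetramethyl-4a,5,6,7,8,8a-hexahydronaphthalen-1(2H)-one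
Product: 22 (1S,2S,4aS,8aS)-4-[(3E)-5-{[tert-butyl(dimethyl)silyl]oxy}-3-methylpent-3-en-1-yl]-3,4a,8,8-tetramethyl-1,2,4a,5,6,7,8,8a-octahydronaphthalene-1,2-diol
Conditions: NaBH4, MeOH–THF, −20 → 0 °C
Reagents that add atoms: none
Why: borohydride reduction of the C6 ketone should occur from the α face, since the β face is blocked by the syn-axial C4β and C10 methyl groups and the 7α-hydroxyl can deliver the reagent on the same α face, giving the axial 6β-alcohol and thus the trans-6β,7α-diol.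

Step 13
Reactants: 22 (1S,2S,4aS,8aS)-4-[(3E)-5-{[tert-butyl(dimethyl)silyl]oxy}-3-methylpent-3-en-1-yl]-3,4a,8,8-tetramethyl-1,2,4a,5,6,7,8,8a-octahydronaphthalene-1,2-diol
Product: 23 (1S,2S,4aS,8aS)-4-[(3E)-5-{[tert-butyl(dimethyl)silyl]oxy}-3-methylpent-3-en-1-yl]-3,4a,8,8-tetramethyl-1,2,4a,5,6,7,8,8a-octahydronaphthalene-1,2-diyl diacetate
Conditions: Ac2O, DMAP, pyridine, 50 °C
Reagents that add atoms: acetic anhydride, CC(=O)OC(C)=O
Why: DMAP-catalysed acetylation with warming should esterify both the allylic 7α-hydroxyl and the hindered axial 6β-hydroxyl with retention, and the silyl ether is unaffected.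

Step 14
Reactants: 23 (1S,2S,4aS,8aS)-4-[(3E)-5-{[tert-butyl(dimethyl)silyl]oxy}-3-methylpent-3-en-1-yl]-3,4a,8,8-tetramethyl-1,2,4a,5,6,7,8,8a-octahydronaphthalene-1,2-diyl diacetate
Product: 24 (1S,2S,4aS,8aS)-4-[(3E)-5-hydroxy-3-methylpent-3-en-1-yl]-3,4a,8,8-tetramethyl-1,2,4a,5,6,7,8,8a-octahydronaphthalene-1,2-diyl diacetate (CNP0187815.1)
Conditions: HF·pyridine, THF–pyridine, 0 → 23 °C
Reagents that add atoms: none
Why: fluoride desilylation under buffered, non-basic conditions should free the primary allylic alcohol without cleaving or migrating the two acetates.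

**Compound list**

1 | 4-methoxy-2,6-dimethylphenol | COc1cc(C)c(O)c(C)c1 | starting material
2 | 4,4-dimethoxy-2,6-dimethylcyclohexa-2,5-dien-1-one | COC1(OC)C=C(C)C(=O)C(C)=C1 | intermediate
3 | 1-methoxy-2-methyl-1-(trimethylsilyloxy)prop-1-ene | COC(O[Si](C)(C)C)=C(C)C | starting material
4 | methyl 2-[(1R)-6,6-dimethoxy-2,4-dimethyl-3-(trimethylsilyloxy)cyclohexa-2,4-dien-1-yl]-2-methylpropanoate | COC1(OC)C=C(C)C(O[Si](C)(C)C)=C(C)[C@@H]1C(C)(C)C(=O)OC | intermediate
5 | 2-[(1R)-6,6-dimethoxy-2,4-dimethyl-3-(trimethylsilyloxy)cyclohexa-2,4-dien-1-yl]-2-methylpropanal | COC1(OC)C=C(C)C(O[Si](C)(C)C)=C(C)[C@@H]1C(C)(C)C=O | intermediate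
6 | 2-[(1R)-6,6-dimethoxy-2,4-dimethyl-3-oxocyclohex-4-en-1-yl]-2-methylpropanal (C2 epimers) | COC1(OC)C=C(C)C(=O)C(C)[C@@H]1C(C)(C)C=O | intermediate
7 | vinyltriphenylphosphonium bromide | C=C[P+](c1ccccc1)(c1ccccc1)c1ccccc1.[Br-] | starting material
8 | sodium (3R)-4,4-dimethoxy-2,6-dimethyl-3-(2-methyl-1-oxopropan-2-yl)cyclohexa-1,5-dien-1-olate | COC1(OC)C=C(C)C([O-])=C(C)[C@@H]1C(C)(C)C=O.[Na+] | intermediate
9 | 2-{(1S,2S)-6,6-dimethoxy-2,4-dimethyl-3-oxo-2-[2-(triphenyl-λ5-phosphanylidene)ethyl]cyclohex-4-en-1-yl}-2-methylpropanal | COC1(OC)C=C(C)C(=O)[C@@](C)(CC=P(c2ccccc2)(c2ccccc2)c2ccccc2)[C@@H]1C(C)(C)C=O | intermediate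
10 | (4aS,8aS)-4,4-dimethoxy-2,5,5,8a-tetramethyl-4a,5,8,8a-tetrahydronaphthalen-1(4H)-one | COC1(OC)C=C(C)C(=O)[C@@]2(C)CC=CC(C)(C)[C@H]12 | intermediate
11 | (4aS,8aS)-4,4-dimethoxy-2,5,5,8a-tetramethyl-3,4,4a,5,6,7,8,8a-octahydronaphthalen-1(2H)-one (C2 epimers) | COC1(OC)CC(C)C(=O)[C@@]2(C)CCCC(C)(C)[C@H]12 | intermediate
12 | potassium (4aS,8aS)-4,4-dimethoxy-2,5,5,8a-tetramethyl-3,4,4a,5,6,7,8,8a-octahydronaphthalen-1-olate | COC1(OC)CC(C)=C([O-])[C@@]2(C)CCCC(C)(C)[C@H]12.[K+] | intermediate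
13 | (4aS,8aS)-4,4-dimethoxy-2,5,5,8a-tetramethyl-3,4,4a,5,6,7,8,8a-octahydronaphthalen-1-yl trifluoromethanesulfonate | COC1(OC)CC(C)=C(OS(=O)(=O)C(F)(F)F)[C@@]2(C)CCCC(C)(C)[C@H]12 | intermediate
14 | (2E)-3-methylpent-2-en-4-yn-1-ol | C#C/C(C)=C/CO | starting material
15 | tert-butyl(dimethyl){[(2E)-3-methylpent-2-en-4-yn-1-yl]oxy}silane | C#C/C(C)=C/CO[Si](C)(C)C(C)(C)C | intermediate
16 | tert-butyl(dimethyl){[(2E)-3-methylpenta-2,4-dien-1-yl]oxy}silane | C=C/C(C)=C/CO[Si](C)(C)C(C)(C)C | intermediate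
17 | 9-[(3E)-5-{[tert-butyl(dimethyl)silyl]oxy}-3-methylpent-3-en-1-yl]-9-borabicyclo[3.3.1]nonane | C(C/C(C)=C/CO[Si](C)(C)C(C)(C)C)B1C2CCCC1CCC2 | intermediate
18 | tert-butyl({(2E)-5-[(4aS,8aS)-4,4-dimethoxy-2,5,5,8a-tetramethyl-3,4,4a,5,6,7,8,8a-octahydronaphthalen-1-yl]-3-methylpent-2-en-1-yl}oxy)dimethylsilane | COC1(OC)CC(C)=C(CC/C(C)=C/CO[Si](C)(C)C(C)(C)C)[C@@]2(C)CCCC(C)(C)[C@H]12 | intermediate
19 | (4aS,8aS)-4-[(3E)-5-{[tert-butyl(dimethyl)silyl]oxy}-3-methylpent-3-en-1-yl]-3,4a,8,8-tetramethyl-4a,5,6,7,8,8a-hexahydronaphthalen-1(2H)-one | O=C1CC(C)=C(CC/C(C)=C/CO[Si](C)(C)C(C)(C)C)[C@@]2(C)CCCC(C)(C)[C@H]12 | intermediate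
20 | potassium dienolate of 19 (C6–O−, C6=C7, C8=C9) | [O-]C1=CC(C)=C(CC/C(C)=C/CO[Si](C)(C)C(C)(C)C)[C@@]2(C)CCCC(C)(C)[C@H]12.[K+] | intermediate
21 | (2S,4aS,8aS)-4-[(3E)-5-{[tert-butyl(dimethyl)silyl]oxy}-3-methylpent-3-en-1-yl]-2-hydroxy-3,4a,8,8-tetramethyl-4a,5,6,7,8,8a-hexahydronaphthalen-1(2H)-one | O=C1[C@@H](O)C(C)=C(CC/C(C)=C/CO[Si](C)(C)C(C)(C)C)[C@@]2(C)CCCC(C)(C)[C@H]12 | intermediate
22 | (1S,2S,4aS,8aS)-4-[(3E)-5-{[tert-butyl(dimethyl)silyl]oxy}-3-methylpent-3-en-1-yl]-3,4a,8,8-tetramethyl-1,2,4a,5,6,7,8,8a-octahydronaphthalene-1,2-diol | O[C@@H]1[C@@H](O)C(C)=C(CC/C(C)=C/CO[Si](C)(C)C(C)(C)C)[C@@]2(C)CCCC(C)(C)[C@H]12 | intermediate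
23 | (1S,2S,4aS,8aS)-4-[(3E)-5-{[tert-butyl(dimethyl)silyl]oxy}-3-methylpent-3-en-1-yl]-3,4a,8,8-tetramethyl-1,2,4a,5,6,7,8,8a-octahydronaphthalene-1,2-diyl diacetate | CC(=O)O[C@@H]1[C@@H](OC(C)=O)C(C)=C(CC/C(C)=C/CO[Si](C)(C)C(C)(C)C)[C@@]2(C)CCCC(C)(C)[C@H]12 | intermediate
24 | (1S,2S,4aS,8aS)-4-[(3E)-5-hydroxy-3-methylpent-3-en-1-yl]-3,4a,8,8-tetramethyl-1,2,4a,5,6,7,8,8a-octahydronaphthalene-1,2-diyl diacetate | CC(=O)O[C@@H]1[C@@H](OC(C)=O)C(C)=C(CC/C(C)=C/CO)[C@@]2(C)CCCC(C)(C)[C@H]12 | target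

**Step count and risks**

Total steps: 14. Longest linear sequence: 12 (steps 1–6 and 9–14).

Steps most likely to fail:

Step 2. The carbonyl is flanked by two methyl groups, so catalyst binding may be weak and facial discrimination poor. The Lewis acid may also ionise the ketal, after which the adduct aromatises by loss of methanol. The fallback sets out from 2 and avoids Lewis acid by using an auxiliary. Isobutyraldehyde is condensed with 1-amino-2-(methoxymethyl)pyrrolidine to the hydrazone (E)-2-(methoxymethyl)-N-(2-methylpropylidene)pyrrolidin-1-amine F1 (the auxiliary is taken as the enantiomer that gives the (5R) adduct in a model run). Its lithium azaenolate (LiN(i-Pr)2, THF, 0 °C), transmetalated with CuBr·SMe2, is added to 2 at −78 °C to give the hydrazone adduct of the keto aldehyde F2, with C5 set by the chelated auxiliary. Hydrazone cleavage with CuCl2 in THF/pH 7 buffer comes back to the route at 6.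

Step 4. The enolate may fragment by retro-Michael loss of the C4 unit, the ylide may add to a second molecule of the phosphonium salt before it reaches the aldehyde, or alkylation at C10 may be insufficiently trans-selective. The fallback sets out from 6 and separates the two bond formations. The enolate 8 is alkylated with allyl bromide (NaH, THF–DMF, 0 °C) to 2-[(1S,2S)-2-allyl-6,6-dimethoxy-2,4-dimethyl-3-oxocyclohex-4-en-1-yl]-2-methylpropanal F3. Wittig methylenation of the aldehyde (Ph3PCH3Br, KOt-Bu, THF, 0 °C) gives (5S,6S)-6-allyl-4,4-dimethoxy-2,6-dimethyl-5-(2-methylbut-3-en-2-yl)cyclohex-2-en-1-one F4. Ring-closing metathesis with the second-generation Grubbs catalyst (CH2Cl2, 40 °C) comes back to the route at 10.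

Step 9. Oxidative addition and transmetalation may be slow at the tetrasubstituted triflate next to the quaternary C10, so that protodeboronation or β-hydride elimination of the alkylborane takes over. The fallback sets out from 13 and from 15 and uses the sterically undemanding alkyne. Sonogashira coupling (Pd(PPh3)2Cl2, CuI, i-Pr2NH, DMF, 60 °C) gives the dienyne tert-butyl({(2E)-5-[(4aS,8aS)-4,4-dimethoxy-2,5,5,8a-tetramethyl-3,4,4a,5,6,7,8,8a-octahydronaphthalen-1-yl]-3-methylpent-2-en-4-yn-1-yl}oxy)dimethylsilane F5. Diimide (from 2-nitrobenzenesulfonylhydrazide, Et3N, CH2Cl2, 23 °C) then saturates the triple bond by way of the (2E,4Z)-triene F6 (not isolated), while the trisubstituted and tetrasubstituted alkenes react far more slowly. This comes back to the route at 18.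

**Further compounds**

F1 | step 2 | (E)-2-(methoxymethyl)-N-(2-methylpropylidene)pyrrolidin-1-amine (hand of the auxiliary not drawn here or in F2) | COCC1CCCN1/N=C/C(C)C
F2 | step 2 | (5R)-4,4-dimethoxy-5-[(E)-1-{[2-(methoxymethyl)pyrrolidin-1-yl]imino}-2-methylpropan-2-yl]-2,6-dimethylcyclohex-2-en-1-one (C6 epimers) | COC1(OC)C=C(C)C(=O)C(C)[C@@H]1C(C)(C)/C=N/N1CCCC1COC
F3 | step 4 | 2-[(1S,2S)-2-allyl-6,6-dimethoxy-2,4-dimethyl-3-oxocyclohex-4-en-1-yl]-2-methylpropanal | COC1(OC)C=C(C)C(=O)[C@@](C)(CC=C)[C@@H]1C(C)(C)C=O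
F4 | step 4 | (5S,6S)-6-allyl-4,4-dimethoxy-2,6-dimethyl-5-(2-methylbut-3-en-2-yl)cyclohex-2-en-1-one | COC1(OC)C=C(C)C(=O)[C@@](C)(CC=C)[C@@H]1C(C)(C)C=C
F5 | step 9 | tert-butyl({(2E)-5-[(4aS,8aS)-4,4-dimethoxy-2,5,5,8a-tetramethyl-3,4,4a,5,6,7,8,8a-octahydronaphthalen-1-yl]-3-methylpent-2-en-4-yn-1-yl}oxy)dimethylsilane | COC1(OC)CC(C)=C(C#C/C(C)=C/CO[Si](C)(C)C(C)(C)C)[C@@]2(C)CCCC(C)(C)[C@H]12
F6 | step 9 | tert-butyl({(2E,4Z)-5-[(4aS,8aS)-4,4-dimethoxy-2,5,5,8a-tetramethyl-3,4,4a,5,6,7,8,8a-octahydronaphthalen-1-yl]-3-methylpenta-2,4-dien-1-yl}oxy)dimethylsilane | COC1(OC)CC(C)=C(/C=C\C(C)=C\CO[Si](C)(C)C(C)(C)C)[C@@]2(C)CCCC(C)(C)[C@H]12
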